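**Strategy.** The bicyclo[3.3.1]nonane is cut at C1–C8 and C5–C6, which returns ring A (C1–C2–C3–C4–C5–C9) to an aromatic 3,5-diprenyl aroylphloroglucinol and the C6–C7–C8 bridge to a geometrically defined α-acetoxymethyl enal. One base-mediated operation under a chiral ammonium ion pair joins the two: conjugate addition at C8, loss of acetate and a second conjugate addition at C6 dearomatise ring A, close ring B and set C1, C5, C7 and C8. The feature exploited is that both prenylated arene carbons become the quaternary bridgeheads flanking the C9 ketone. The precursors are the silyl-protected diprenyl acylphloroglucinol 6 and enal 12, whose formyl carbon is later grown into the geranyl chain by alkyl–alkenyl cross-coupling.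

Key step: step 8

Numbering used: bridgeheads C1 (next to C8) and C5, bridging ketone C9, aroyl-dione bridge C2–C3–C4, methylene C6, methine C7, quaternary C8; geranyl carbons are primed (C1′ is the former formyl carbon).

Assumption: the cinchonidinium ion pair is taken to select the antipode drawn; if it selects the other, the pseudoenantiomeric O-allyl-N-(9-anthracenylmethyl)cinchoninium bromide takes its place in step 8 with nothing else changed. Enolised triketones are drawn as the C4-enol tautomer.

**Route**

Step 1
Reactants: 1 phloroglucinol; 2 3-hydroxybenzoic acid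
Product: 3 (3-hydroxyphenyl)(2,4,6-trihydroxyphenyl)methanone
Conditions: P2O5 in MeSO3H (Eaton's reagent), 70 °C; ice-water
Reagents that add atoms: none
Why: Friedel–Crafts acylation, in which the acylium ion or mixed anhydride formed from 2 in the dehydrating acid attacks the very electron-rich triol once and then leaves a deactivated ring, and because the acid has no ortho hydroxyl the ketone cannot close to a xanthone.

Step 2
Reactants: 3 (3-hydroxyphenyl)(2,4,6-trihydroxyphenyl)methanone; 4 prenyl bromide
Product: 5 (3-hydroxyphenyl)[2,4,6-trihydroxy-3,5-bis(3-methylbut-2-enyl)phenyl]methanone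
Conditions: 4 (2.1 equiv), DBU (2.2 equiv), THF, 0 → 23 °C
Reagents that add atoms: none
Why: C-alkylation of an acylphloroglucinolate with an allylic bromide, in which DBU ionises only the vinylogous-acid hydroxyls of ring A so that its two free ring carbons react as soft nucleophiles while the less acidic 3′-OH stays protonated and is not etherified.

Step 3
Reactants: 5 (3-hydroxyphenyl)[2,4,6-trihydroxy-3,5-bis(3-methylbut-2-enyl)phenyl]methanone
Product: 6 [2,4,6-trihydroxy-3,5-bis(3-methylbut-2-enyl)phenyl][3-(triisopropylsilyloxy)phenyl]methanone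
Conditions: i-Pr3SiCl (1.05 equiv), imidazole, CH2Cl2/DMF, 0 °C
Reagents that add atoms: chlorotriisopropylsilane, CC(C)[Si](Cl)(C(C)C)C(C)C
Why: Sterically selective phenol silylation, since after step 2 the 3′-hydroxyl is the only one without two ortho substituents and the bulky chlorosilane should leave the three flanked hydroxyls of ring A free for the key step.

Step 4
Reactants: 7 5-bromo-2-methylpent-2-ene (homoprenyl bromide)
Product: 8 6-methylhept-5-en-1-yne
Conditions: LiC≡CH·H2NCH2CH2NH2, DMSO, 10 → 23 °C
Reagents that add atoms: lithium acetylide ethylenediamine complex, [Li]C#C.NCCN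
Why: SN2 alkylation of lithium acetylide by a primary bromide in a dipolar aprotic solvent.

Step 5
Reactants: 8 6-methylhept-5-en-1-yne
Product: 9 7-methyloct-6-en-2-yn-1-ol
Conditions: n-BuLi, THF, −78 °C; (CH2O)n, −78 → 23 °C; H2O
Reagents that add atoms: paraformaldehyde (formaldehyde), C=O
Why: Hydroxymethylation of a terminal alkyne by addition of its alkynyllithium to formaldehyde.

Step 6
Reactants: 9 7-methyloct-6-en-2-yn-1-ol
Product: 11 (E)-2-(hydroxymethyl)-3,7-dimethylocta-2,6-dienal, via vinylmagnesium alkoxide 10 (not isolated)
Conditions: MeMgBr (5 equiv), Fe(acac)3 (15 mol%), THF, −78 → 0 °C; then DMF, 0 → 23 °C; aqueous work-up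
Reagents that add atoms: methylmagnesium bromide, C[Mg]Br; N,N-dimethylformamide, CN(C)C=O
Why: Alkoxide-directed iron-catalysed syn-carbomagnesiation of a propargylic alcohol puts methyl on the distal alkyne carbon and magnesium on C2 cis to it, and formylation of this configurationally stable alkenylmagnesium with DMF goes with retention, so the formyl group ends cis to the C3 methyl and trans to the chain, which is the (E)-enal.

Step 7
Reactants: 11 (E)-2-(hydroxymethyl)-3,7-dimethylocta-2,6-dienal
Product: 12 (E)-2-(acetoxymethyl)-3,7-dimethylocta-2,6-dienal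
Conditions: Ac2O, pyridine, CH2Cl2, 0 °C
Reagents that add atoms: acetic anhydride, CC(=O)OC(C)=O
Why: O-acetylation of the primary allylic alcohol under mild pyridine conditions that should leave the tetrasubstituted enal geometry untouched.

Step 8
Reactants: 6 [2,4,6-trihydroxy-3,5-bis(3-methylbut-2-enyl)phenyl][3-(triisopropylsilyloxy)phenyl]methanone; 12 (E)-2-(acetoxymethyl)-3,7-dimethylocta-2,6-dienal
Product: 15 C7-formyl bicyclo[3.3.1]nonane trione silyl ether, via acrolein adduct 13 (not isolated), via adamantanol 14 (not isolated)
Conditions: CsOH·H2O (5 equiv), O-allyl-N-(9-anthracenylmethyl)cinchonidinium bromide (20 mol%), 4 Å MS, CH2Cl2, −50 °C; filter, evaporate; then KN(SiMe3)2 (3 equiv), THF, 65 °C; aq. HCl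
Reagents that add atoms: none
Why: Within the chiral ammonium ion pair the phloroglucinolate of 6 adds through one prenylated carbon to the β-carbon of 12 (C1–C8), the enolate expels acetate (E1cB) to give the 2-substituted acrolein 13, and the second prenylated carbon closes ring B by 6-endo-trig Michael addition onto the new methylene (C5–C6), which makes both bridgeheads quaternary and so fixes ring A in its dearomatised form. This is the known alkylative dearomatisation–annulation of diprenyl acylphloroglucinols with α-acetoxymethyl enals in its cinchona phase-transfer form. Kinetic protonation of the C7 enolate from the exo face should leave the formyl group axial, where the C3 enolate captures it in a 6-exo-trig aldol as adamantanol 14; the amide base at 65 °C reverses that aldol and epimerises C7, so the material should drain to the equatorial aldehyde, which cannot reach C3. C1 and C5 are set together because the ion pair decides, on a given arene face, which of the two enantiotopic prenylated carbons takes C8 and the short tether forces the other to bond on the same face; C8 is set in the first Michael addition by the face of the (E)-enal that is presented, modelled with the small methyl over ring A and the formyl group over the C2 oxygen, where the cation sits between that oxygen and the aroyl oxygen; C7 is thermodynamic. The step needs C- over O-alkylation and attack at the prenylated rather than the aroylated ring carbon, which the soft hindered acceptor and the higher charge density at C1/C5 should secure, and it needs the enal to keep its geometry, which the low temperature of the bond-forming stage protects. Neither bridgehead can invert in the thermal stage without both new bonds breaking.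

Step 9
Reactants: 15 C7-formyl bicyclo[3.3.1]nonane trione silyl ether
Product: 16 C4 methyl enol ether of 15
Conditions: Me3SiCHN2, i-Pr2NEt, MeCN/MeOH, 0 → 23 °C
Reagents that add atoms: trimethylsilyldiazomethane, C[Si](C)(C)C=[N+]=[N-]
Why: O-methylation of the strongly acidic enolised triketone by a diazoalkane, expected at the less hindered C4 oxygen (the site is immaterial because step 14 removes the group), which masks the acid before the phosphine–iodine and organozinc steps and leaves the aldehyde, ketones and silyl ether alone.

Step 10
Reactants: 16 C4 methyl enol ether of 15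
Product: 17 C7 hydroxymethyl compound
Conditions: NaBH4, MeOH/THF, −40 °C
Reagents that add atoms: none
Why: Chemoselective borohydride reduction, the aldehyde being far more electrophilic than the C9 ketone held between two quaternary carbons and than the cross-conjugated vinylogous ester and aryl ketone; C7 is not touched.

Step 11
Reactants: 17 C7 hydroxymethyl compound
Product: 18 C7 iodomethyl compound
Conditions: PPh3, imidazole, I2 (premixed), toluene/MeCN, 0 → 45 °C
Reagents that add atoms: iodine, II
Why: Appel-type iodination, in which iodide displaces the alkoxyphosphonium group by SN2 at the primary carbon; premixing leaves no free iodine for the trisubstituted alkenes and the masked enol cannot be turned into a β-iodoenone.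

Step 12
Reactants: 8 6-methylhept-5-en-1-yne
Product: 20 (E)-1-iodo-2,6-dimethylhepta-1,5-diene, via vinylalane 19 (not isolated)
Conditions: Me3Al (2 equiv), Cp2ZrCl2 (25 mol%), CH2Cl2, 0 → 23 °C; then I2, THF, −30 → 0 °C
Reagents that add atoms: trimethylaluminium, C[Al](C)C; iodine, II
Why: Zirconium-catalysed methylalumination (Negishi carboalumination) adds methyl and aluminium syn across the terminal alkyne with aluminium on the terminal carbon, and iodinolysis with retention gives the (E)-alkenyl iodide.

Step 13
Reactants: 18 C7 iodomethyl compound; 20 (E)-1-iodo-2,6-dimethylhepta-1,5-diene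
Product: 22 geranylated methyl enol ether silyl ether, via alkylzinc iodide 21 (not isolated)
Conditions: Zn dust (Me3SiCl-activated), LiCl, THF, 40 °C; then 20, PdCl2(dppf) (5 mol%), THF, 50 °C
Reagents that add atoms: none
Why: Negishi sp3–sp2 coupling, in which zinc inserts into the primary C–I bond to give an alkylzinc iodide that tolerates the ketones and the vinylogous ester, and palladium joins it to the alkenyl iodide with retention of the (E) geometry fixed in step 12, the wide-bite-angle diphosphine favouring reductive elimination over β-hydride loss.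

Step 14
Reactants: 22 geranylated methyl enol ether silyl ether
Product: 23 target, 3-(3-hydroxybenzoyl)-4-hydroxy-8-methyl-7-[(2E)-3,7-dimethylocta-2,6-dienyl]-8-(4-methylpent-3-enyl)-1,5-bis(3-methylbut-2-enyl)bicyclo[3.3.1]non-3-ene-2,9-dione
Conditions: LiOH·H2O, dioxane/H2O, 90 °C; aq. HCl
Reagents that add atoms: lithium hydroxide monohydrate (supplies the C4 oxygen), [Li+].[OH-].O
Why: Hydroxide adds to C4 of the vinylogous ester and expels methoxide (addition–elimination) and also cleaves the base-labile aryl silyl ether, so both masks fall in one operation, while no stereocentre is at risk because the bridgeheads and C8 are quaternary and C7 is no longer α to a carbonyl.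

**Compound list**

1 | phloroglucinol (benzene-1,3,5-triol) | Oc1cc(O)cc(O)c1 | starting material
2 | 3-hydroxybenzoic acid | OC(=O)c1cccc(O)c1 | starting material
3 | (3-hydroxyphenyl)(2,4,6-trihydroxyphenyl)methanone | O=C(c1cccc(O)c1)c1c(O)cc(O)cc1O | intermediate
4 | prenyl bromide (1-bromo-3-methylbut-2-ene) | CC(C)=CCBr | starting material
5 | (3-hydroxyphenyl)[2,4,6-trihydroxy-3,5-bis(3-methylbut-2-enyl)phenyl]methanone | CC(C)=CCc1c(O)c(CC=C(C)C)c(O)c(C(=O)c2cccc(O)c2)c1O | intermediate
6 | [2,4,6-trihydroxy-3,5-bis(3-methylbut-2-enyl)phenyl][3-(triisopropylsilyloxy)phenyl]methanone | CC(C)=CCc1c(O)c(CC=C(C)C)c(O)c(C(=O)c2cccc(O[Si](C(C)C)(C(C)C)C(C)C)c2)c1O | intermediate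
7 | 5-bromo-2-methylpent-2-ene (homoprenyl bromide) | CC(C)=CCCBr | starting material
8 | 6-methylhept-5-en-1-yne | CC(C)=CCCC#C | intermediate
9 | 7-methyloct-6-en-2-yn-1-ol | CC(C)=CCCC#CCO | intermediate
10 | vinylmagnesium alkoxide: bromomagnesium 2-(bromomagnesio)-3,7-dimethylocta-2,6-dien-1-olate, magnesium on C2 cis to the C3 methyl | CC(C)=CCC/C(C)=C(/[Mg]Br)CO[Mg]Br | intermediate
11 | (E)-2-(hydroxymethyl)-3,7-dimethylocta-2,6-dienal (formyl cis to the C3 methyl) | CC(C)=CCC/C(C)=C(/C=O)CO | intermediate
12 | (E)-2-(acetoxymethyl)-3,7-dimethylocta-2,6-dienal | CC(C)=CCC/C(C)=C(/C=O)COC(C)=O | intermediate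
13 | acrolein adduct: ring A dearomatised at C1, which carries its prenyl group and C8 (methyl, 4-methylpent-3-enyl, 1-formylvinyl); C1 and C8 configured as in 15; present as its caesium salt, drawn as a neutral tautomer | C=C(C=O)[C@](C)(CCC=C(C)C)[C@]1(CC=C(C)C)C(=O)C(C(=O)c2cccc(O[Si](C(C)C)(C(C)C)C(C)C)c2)=C(O)C(CC=C(C)C)=C1O | intermediate
14 | adamantanol: aldol adduct in which the former formyl carbon bridges C7 and C3 (C3 now quaternary with the aroyl group, C2, C4 and C9 ketones); carbinol OH on the side of C6, away from C8; C7 hydrogen exo | O[C@H]4[C@H]1C[C@]2(CC=C(C)C)C(=O)[C@@](CC=C(C)C)(C(=O)[C@@]4(C(=O)c3cccc(O[Si](C(C)C)(C(C)C)C(C)C)c3)C2=O)[C@@]1(C)CCC=C(C)C | intermediate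
15 | C7-formyl bicyclo[3.3.1]nonane trione silyl ether: 4-hydroxy-8-methyl-8-(4-methylpent-3-enyl)-1,5-bis(3-methylbut-2-enyl)-3-[3-(triisopropylsilyloxy)benzoyl]-2,9-dioxobicyclo[3.3.1]non-3-ene-7-carbaldehyde; formyl equatorial on ring B (exo, away from the C2–C4 bridge); C8 methyl axial on the C9 side; C8 4-methylpent-3-enyl equatorial and trans to the formyl group | O=C[C@@H]1C[C@]2(CC=C(C)C)C(=O)[C@@](CC=C(C)C)(C(=O)C(C(=O)c3cccc(O[Si](C(C)C)(C(C)C)C(C)C)c3)=C2O)[C@@]1(C)CCC=C(C)C | intermediate
16 | C4 methyl enol ether of 15 (4-methoxy; configuration as in 15) | O=C[C@@H]1C[C@]2(CC=C(C)C)C(=O)[C@@](CC=C(C)C)(C(=O)C(C(=O)c3cccc(O[Si](C(C)C)(C(C)C)C(C)C)c3)=C2OC)[C@@]1(C)CCC=C(C)C | intermediate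
17 | C7 hydroxymethyl compound (primary alcohol from 16; configuration as in 15) | OC[C@@H]1C[C@]2(CC=C(C)C)C(=O)[C@@](CC=C(C)C)(C(=O)C(C(=O)c3cccc(O[Si](C(C)C)(C(C)C)C(C)C)c3)=C2OC)[C@@]1(C)CCC=C(C)C | intermediate
18 | C7 iodomethyl compound (primary iodide from 17; configuration as in 15) | IC[C@@H]1C[C@]2(CC=C(C)C)C(=O)[C@@](CC=C(C)C)(C(=O)C(C(=O)c3cccc(O[Si](C(C)C)(C(C)C)C(C)C)c3)=C2OC)[C@@]1(C)CCC=C(C)C | intermediate
19 | vinylalane: (E)-(2,6-dimethylhepta-1,5-dienyl)dimethylalane | CC(C)=CCC/C(C)=C/[Al](C)C | intermediate
20 | (E)-1-iodo-2,6-dimethylhepta-1,5-diene | CC(C)=CCC/C(C)=C/I | intermediate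
21 | alkylzinc iodide formed from 18 at C1′ | I[Zn]C[C@@H]1C[C@]2(CC=C(C)C)C(=O)[C@@](CC=C(C)C)(C(=O)C(C(=O)c3cccc(O[Si](C(C)C)(C(C)C)C(C)C)c3)=C2OC)[C@@]1(C)CCC=C(C)C | intermediate
22 | geranylated methyl enol ether silyl ether: 7-[(2E)-3,7-dimethylocta-2,6-dienyl]-4-methoxy compound with the aryl silyl ether in place; configuration as in 23 | CC(C)=CCC/C(C)=C/C[C@@H]1C[C@]2(CC=C(C)C)C(=O)[C@@](CC=C(C)C)(C(=O)C(C(=O)c3cccc(O[Si](C(C)C)(C(C)C)C(C)C)c3)=C2OC)[C@@]1(C)CCC=C(C)C | intermediate
23 | 3-(3-hydroxybenzoyl)-4-hydroxy-8-methyl-7-[(2E)-3,7-dimethylocta-2,6-dienyl]-8-(4-methylpent-3-enyl)-1,5-bis(3-methylbut-2-enyl)bicyclo[3.3.1]non-3-ene-2,9-dione; geranyl equatorial (exo) at C7, C8 methyl axial on the C9 side, C8 4-methylpent-3-enyl equatorial and trans to geranyl | CC(C)=CCC/C(C)=C/C[C@@H]1C[C@]2(CC=C(C)C)C(=O)[C@@](CC=C(C)C)(C(=O)C(C(=O)c3cccc(O)c3)=C2O)[C@@]1(C)CCC=C(C)C | target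

**Totals**

Total step count: 14.
Longest linear sequence: 10 steps (7 → 8 → 9 → 11 → 12 → 15 → 16 → 17 → 18 → 22 → 23).

**Steps most likely to fail**

1. Step 8. The chiral ion pair may discriminate poorly between the two enantiotopic prenylated carbons, or the enal β-carbon may be attacked on both faces, so that enantiomeric purity or the C8 configuration erodes. Fallback, setting out from 6 and 12: the chiral salt is dropped and the annulation is run with KN(SiMe3)2 alone in THF at 65 °C, the achiral thermodynamic form of the same cascade. This should give the racemate, that is 15 together with its mirror image ent-15 F1. A C8 epimer, being a diastereomer, is removed on silica, and the antipodes are parted by preparative chromatography on a cellulose tris(3,5-dimethylphenylcarbamate) phase. The route is rejoined at 15.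

2. Step 13. Zinc may insert only slowly into the β-branched primary C–I bond, the transient C1′ radical may cyclise onto a neighbouring trisubstituted alkene, or β-hydride elimination may compete at the alkylpalladium stage. Fallback, setting out from 20 and 18: the roles are reversed so that no organometal is made on the polycycle. Iodine–lithium exchange on 20 (t-BuLi, Et2O, −78 °C) followed by ZnCl2 gives (E)-(2,6-dimethylhepta-1,5-dienyl)zinc chloride F2. This is coupled with the alkyl iodide 18 under Pd2(dba)3, tricyclopentylphosphine and N-methylimidazole in THF/N-methylpyrrolidone at 80 °C, the established coupling of unactivated primary alkyl iodides with alkenylzinc halides. The route is rejoined at 22.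

3. Step 6. Carbometalation of the internal alkyne may be incomplete or misdirected, or the hindered alkenylmagnesium may be protonated before it is formylated, returning a trisubstituted allylic alcohol. Fallback, setting out from 8: lithiation and ClCO2Me give methyl 7-methyloct-6-en-2-ynoate F3. Lithium dimethylcuprate Me2CuLi adds syn at −78 °C and the alkenylcopper is quenched with iodine to methyl (E)-2-iodo-3,7-dimethylocta-2,6-dienoate F4, with iodine cis to the new methyl. Reduction with i-Bu2AlH gives (E)-2-iodo-3,7-dimethylocta-2,6-dien-1-ol F5. Deprotonation, iodine–lithium exchange with t-BuLi and quenching with DMF give 11, where the route is rejoined.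

**Further compounds**

F1 | step 8 | ent-15, mirror image of the C7-formyl bicyclo[3.3.1]nonane trione silyl ether | O=C[C@H]1C[C@@]2(CC=C(C)C)C(=O)[C@](CC=C(C)C)(C(=O)C(C(=O)c3cccc(O[Si](C(C)C)(C(C)C)C(C)C)c3)=C2O)[C@]1(C)CCC=C(C)C
F2 | step 13 | (E)-(2,6-dimethylhepta-1,5-dienyl)zinc chloride | CC(C)=CCC/C(C)=C/[Zn]Cl
F3 | step 6 | methyl 7-methyloct-6-en-2-ynoate | CC(C)=CCCC#CC(=O)OC
F4 | step 6 | methyl (E)-2-iodo-3,7-dimethylocta-2,6-dienoate | CC(C)=CCC/C(C)=C(/I)C(=O)OC
F5 | step 6 | (E)-2-iodo-3,7-dimethylocta-2,6-dien-1-ol | CC(C)=CCC/C(C)=C(/I)CO
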